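## The problem

The target is one enantiomer of a 2,5-diaryloxolane: 4-hydroxy-3,5-dimethoxyphenyl (syringyl) rings on C2 and C5, hydroxymethyl groups on C3 and C4, and four contiguous stereocentres on one five-membered ring. Oxolane numbering is used throughout; ring A is the aryl group on C2 and ring B the one on C5. The constitution is symmetric but the configuration (2S,3R,4R,5R) is not: the aryl groups are 2,5-cis and the hydroxymethyl groups 3,4-trans, so C2/C3 are trans while C4/C5 are cis. No symmetry can be used, and the two benzylic carbons must be made in different ways. C3 has no neighbour to lean on and must come from an enantioselective step; it can then direct C4 (trans, on a five-membered template), C4 can direct the C5 carbinol by 1,2-induction, and C2 can be set last, trans to C3. Both ring C–O bonds are para-hydroxybenzylic: once the neighbouring phenol is free, acid, base or heat can open them through a quinone methide and reclose them, which would relax the less stable cis C4/C5 pair; the electron-rich phenols are also easily oxidised. The ring B phenol should therefore stay masked until the last step, and that step must be mild. The enabling feature is that C2 is benzylic, para to the phenolic hydroxyl of ring A, and four atoms from the oxygen on C5 (O–C5–C4–C3–C2): two-electron oxidation of ring A makes C2 the exocyclic carbon of a para-quinone methide, placed for attack by that oxygen, so the oxolane can be closed by C–H oxidation without a leaving group at C2.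

## Retrosynthesis

**19 to 18.** Only three O–Si bonds are cut: the target 19 is traced to its tris-silyl derivative 18, with both primary alcohols and the ring B phenol as tert-butyldimethylsilyl (TBS) ethers and the ring A phenol free. A silyl ether on ring B is preferred to an electron-poor sulfonate because it leaves with the other two in one buffered fluoride step, without hot alkoxide or amide base acting on a para-hydroxybenzylic ether. The price is that chemoselectivity in the oxidation rests on the potential gap between a free phenol and a phenol ether. The forward step only has to avoid opening the ring.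

**18 to 16 (O1–C2).** The O1–C2 bond is cut, leading through the quinone methide 17 to the open-chain phenol 16, in which C2 is a plain benzylic CH2. The neighbouring cut, O1–C5, would close the ring at a C5 cation and leave the cis C4/C5 relation to thermodynamic control, which favours the wrong epimer. The O1–C2 cut instead puts the only stereo-undefined event at the carbon that wants to be trans to its neighbour. Precursor 16 has one ring and one stereocentre fewer and needs no functional group at C2. The forward reaction must oxidise ring A and not ring B, close 5-exo through the C5 oxygen alone, and give the 2,3-trans ring.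

**16 to 13 (protecting-group and oxidation-level changes).** Phenol 16 comes from its benzyl ether 15, 15 from triol 14 by silylation of the two primary hydroxyls, and 14 from hydroxy lactone 13 by reduction. No skeletal bond is cut. The lactone in 13 ties the two future hydroxymethyl carbons into a ring, which is what allows C3 to control C4. It has to be opened before the key step, since a trans-fused bicycle cannot form. The forward steps need a hydride that spares silyl and benzyl ethers, silylation selective for primary over hindered secondary benzylic hydroxyl, and hydrogenolysis that spares the C5 benzylic alcohol.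

**13 to 8 + 9 (C4–C5).** The C4–C5 bond is cut by an aldol disconnection into the β-benzyl lactone 8 and the ring B aldehyde 9. This divides the molecule into two halves of equal size, both derived from one phenolic aldehyde. The lactone enolate should add trans to the C3 arm, setting C4. The carbinol at C5 is less secure in the C–C bond formation, so the epimer mixture 11 is converged by oxidation to keto lactone 12 and substrate-controlled reduction to 13. A C3–C4 cut (conjugate addition to a butenolide) would build both centres at once but offers no reliable handle for the C5 carbinol.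

**8 to 2 + 3 (benzylic C–C3 bond and the C3 stereocentre).** Lactone 8 is traced through half-ester 6 to the alkylidene succinate 5, and 5 to the benzyl-protected aldehyde 2 and dimethyl succinate 3 by a Stobbe disconnection. This is preferred to an auxiliary-based alkylation because the condensation delivers the two carboxyl groups already differentiated (one ester, one acid). The free acid is also the binding site that itaconate-type asymmetric hydrogenation requires, so the only stereocentre without a neighbour is set by catalysis. Reduction of the ester, not the acid, then gives the β-substituted lactone.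

**2 and 9 to 1.** Both aldehydes are ethers of syringaldehyde 1: a benzyl ether for ring A, to be removed by hydrogenolysis just before the oxidation, and a silyl ether for ring B, which stays to the end. The two masks encode the later difference in oxidisability between the rings.

## Roads not taken

Alternative 1: The cut runs through C2–C3 and O1–C2 in a [4+1] sense. A benzylic sulfonium salt A3 would be deprotonated to its ylide and added to the unsubstituted alkene carbon of the aroylbutenedioate A2. The keto ester enolate then closes through oxygen with loss of the sulfide and gives the 2,3-trans dihydrofuran diester A1. Hydrogenation of C4=C5 and reduction of both esters would finish the skeleton. Its merit is convergence: two bonds, the ring and all carbons arrive in one step from two fragments of similar size, and the route would be clearly shorter than the chosen one. Its weak points lie after the annulation. The C4=C5 bond of A1 is a tetrasubstituted, donor–acceptor enol ether, among the least reactive alkenes in hydrogenation. Hydrogen would also have to enter from the face that carries the adjacent C3 substituent in order to give 3,4-trans and 2,5-cis; an undirected catalyst should prefer the other face and set both new centres wrongly. A directing hydroxymethyl group at C3 would first require differentiating the two esters. Conditions forcing enough to reduce this alkene also threaten the benzylic C–O bonds and invite aromatisation to the furan. Absolute control would need a stoichiometric chiral sulfide on an electron-rich, ionisation-prone benzyl sulfonium salt. In step count this road is better. The chosen plan sets against it that each stereocentre is formed by a reaction running with its natural preference, and that the last one (C2) forms trans to its neighbour.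

Alternative 2: The cut is C4–C5 together with the lactone C–O bond. A chiral triazolylidene carbene would convert the silyloxy enal A5 into a homoenolate, which adds to the mesylated aldehyde A6; the alkoxide lactonises to the cis lactone A4. In making the cis C4/C5 pair this road is better on paper than the chosen plan: one catalytic step that sets relative and absolute configuration, against aldol, oxidation and reduction. The weak points are the substrate class and the endgame. The β-substituent of A5 is an alkyl-type CH2OSi group; such enals are poorer partners than cinnamaldehydes in intermolecular annulations with aldehydes, and cis/trans and enantioselectivity are then less dependable. The γ-oxygen also offers an elimination pathway from the acyl-azolium stage. After A4, the C3 hydroxymethyl carbon must still be introduced by enolate chemistry, the lactone carbonyl turned into the C2 benzylic carbon by arylation at the lactol oxidation level, and the sulfonate removed under forcing base. That is five or six further operations, with the C2 configuration decided at an oxocarbenium ion. The chosen plan sets against it dependable absolute control by hydrogenation of an itaconate-type acid, and a C2-forming step that needs neither a leaving group nor a Lewis acid.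

Alternative 3: The cut is O1–C5 and C4–C5. A rhodium carboxylate catalyst would turn the aryldiazomethane A9 into a carbene, which is captured by the ring oxygen of the trans dihydropyran A8. The oxonium ylide would contract by a [2,3] shift to the vinyl oxolane A7, whose vinyl group is a masked hydroxymethyl. The attraction is that the ring, two stereocentres and the C4 carbon substituent appear in one step, with chirality relayed through a five-membered cyclic transition state. The weaknesses are several. A9 is a donor-only, electron-rich diazo compound: unstable, prone to azine and stilbene formation, and not the type that gives clean intermolecular oxonium ylide chemistry with ethers. Cyclopropanation of the ring alkene and a [1,2] shift compete. The shift must deliver one of four diastereomers (2,5-cis and 4,5-cis), and which face of the ylide carbon reacts is not under obvious control. A8 needs its own enantioselective synthesis, and the vinyl group must be cleaved oxidatively in the presence of two electron-rich arenes. If the shift were selective this road would reach the ring earlier than the chosen plan. The chosen plan is longer but rests on precedented steps and a ring closure whose stereochemical outcome is also the thermodynamic one.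

Key step: step 12

Assumption: the (S,S) ligand in step 3 is assigned by analogy with related itaconate half-esters; whichever antipode of the ligand delivers the (R)-acid 6 is the one to use.

## Route

TBS = tert-butyldimethylsilyl.

Step 1
Reactants: 1 syringaldehyde (4-hydroxy-3,5-dimethoxybenzaldehyde)
Product: 2 4-benzyloxy-3,5-dimethoxybenzaldehyde
Conditions: BnBr, K2CO3, DMF, 60 °C
Reagents that add atoms: benzyl bromide, BrCc1ccccc1
Why: Williamson etherification of the phenoxide; the phenol must be masked because a phenoxide would deactivate the aldehyde in the condensation that follows, and a benzyl ether can later be removed without touching silyl ethers.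

Step 2
Reactants: 2 4-benzyloxy-3,5-dimethoxybenzaldehyde; 3 dimethyl succinate
Product: 5 (E)-4-(4-benzyloxy-3,5-dimethoxyphenyl)-3-(methoxycarbonyl)but-3-enoic acid, via paraconate ester 4 (not isolated)
Conditions: NaOMe, MeOH, reflux; then aq. HCl
Reagents that add atoms: none
Why: Stobbe condensation: the succinate enolate adds to the aldehyde, the alkoxide lactonises to 4, and base-induced ring opening gives the half-ester with the aryl group trans to the conjugated ester; the two carboxyl groups emerge differentiated.

Step 3
Reactants: 5 (E)-4-(4-benzyloxy-3,5-dimethoxyphenyl)-3-(methoxycarbonyl)but-3-enoic acid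
Product: 6 (R)-4-(4-benzyloxy-3,5-dimethoxyphenyl)-3-(methoxycarbonyl)butanoic acid
Conditions: [Rh(cod)((S,S)-Et-DuPhos)]BF4 (1 mol%), NaOMe (0.1 equiv), H2 (5 bar), MeOH, rt
Reagents that add atoms: none
Why: Asymmetric hydrogenation of an itaconate-type half-ester: the carboxylate binds the cationic monovalent rhodium centre beside the alkene, and the chiral bisphosphine selects the alkene face, setting the future C3; a homogeneous rhodium catalyst does not cleave the benzyl ether.

Step 4
Reactants: 6 (R)-4-(4-benzyloxy-3,5-dimethoxyphenyl)-3-(methoxycarbonyl)butanoic acid
Product: 8 (R)-4-(4-benzyloxy-3,5-dimethoxybenzyl)oxolan-2-one, via hydroxy acid 7 (not isolated)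
Conditions: KOH (1 equiv), EtOH; CaCl2, NaBH4, −10 °C to rt; then 2 M HCl, rt
Reagents that add atoms: none
Why: Chemoselective ester reduction: Ca(BH4)2 made in situ reduces the ester but not the carboxylate, and acidification lactonises hydroxy acid 7; reducing the ester (not the acid) puts the benzyl group on the β-carbon, and the stereocentre is not touched.

Step 5
Reactants: 1 syringaldehyde
Product: 9 4-(tert-butyldimethylsilyloxy)-3,5-dimethoxybenzaldehyde
Conditions: TBSCl, imidazole, DMF, rt
Reagents that add atoms: tert-butyldimethylsilyl chloride, CC(C)(C)[Si](C)(C)Cl
Why: Standard silylation of a phenol; the silyl ether flanked by two methoxy groups is robust to enolates, hydrides and hydrogenolysis and keeps ring B unoxidisable relative to a free phenol.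

Step 6
Reactants: 8 (R)-4-(4-benzyloxy-3,5-dimethoxybenzyl)oxolan-2-one; 9 4-(tert-butyldimethylsilyloxy)-3,5-dimethoxybenzaldehyde
Product: 11 (3S,4R)-4-(4-benzyloxy-3,5-dimethoxybenzyl)-3-{[4-(tert-butyldimethylsilyloxy)-3,5-dimethoxyphenyl](hydroxy)methyl}oxolan-2-one as both carbinol epimers, via lithium enolate 10 (not isolated)
Conditions: LiN(iPr)2, THF, −78 °C; then 9, −78 °C; aq. NH4Cl at −78 °C
Reagents that add atoms: none
Why: Aldol addition of a lactone lithium enolate: the aldehyde approaches the planar enolate anti to the benzyl arm, giving the trans lactone (C4 of the target). The chair transition state of the ring-locked E(O)-enolate should lean toward the anti carbinol, but this is not relied on and both epimers are carried forward.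

Step 7
Reactants: 11 aldol adducts (both carbinol epimers)
Product: 12 (3S,4R)-4-(4-benzyloxy-3,5-dimethoxybenzyl)-3-[4-(tert-butyldimethylsilyloxy)-3,5-dimethoxybenzoyl]oxolan-2-one
Conditions: Dess–Martin periodinane, CH2Cl2, 0 °C to rt
Reagents that add atoms: none
Why: Dess–Martin oxidation converts both epimers into one keto lactone; the carbon between the two carbonyl groups is epimerisable but rests in the trans arrangement, which is the stable one.

Step 8
Reactants: 12 keto lactone
Product: 13 (3S,4R)-4-(4-benzyloxy-3,5-dimethoxybenzyl)-3-{(R)-[4-(tert-butyldimethylsilyloxy)-3,5-dimethoxyphenyl](hydroxy)methyl}oxolan-2-one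
Conditions: KBH(sBu)3, THF, −78 °C; aq. NH4Cl
Reagents that add atoms: none
Why: Substrate-controlled hydride reduction under polar Felkin–Anh control: with the weakly chelating potassium counter-ion the lactone carbonyl should lie anti to the incoming hydride, the ketone oxygen next to the ring carbon and the aryl group next to the α-hydrogen. Hydride then enters from the open outer face and gives the (R)-carbinol, which is the anti relation that becomes cis C4/C5 in the oxolane.

Step 9
Reactants: 13 hydroxy lactone
Product: 14 (1R,2R,3R)-4-(4-benzyloxy-3,5-dimethoxyphenyl)-1-[4-(tert-butyldimethylsilyloxy)-3,5-dimethoxyphenyl]-2,3-bis(hydroxymethyl)butan-1-ol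
Conditions: LiBH4, THF, MeOH (1 equiv), 0 °C to rt; aq. NH4Cl
Reagents that add atoms: none
Why: LiBH4 reduces lactones to diols and leaves aryl silyl and benzyl ethers alone; no stereocentre is at risk, since the former α-carbon is no longer next to a carbonyl group after reduction.

Step 10
Reactants: 14 triol
Product: 15 (1R,2R,3R)-4-(4-benzyloxy-3,5-dimethoxyphenyl)-1-[4-(tert-butyldimethylsilyloxy)-3,5-dimethoxyphenyl]-2,3-bis(tert-butyldimethylsilyloxymethyl)butan-1-ol
Conditions: TBSCl (2.2 equiv), imidazole, CH2Cl2, −20 to 0 °C
Reagents that add atoms: tert-butyldimethylsilyl chloride, CC(C)(C)[Si](C)(C)Cl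
Why: Selective silylation: the two primary hydroxyls react far faster with a bulky silyl chloride than the secondary benzylic hydroxyl, which is flanked by an aryl ring and a branched carbon; the hydroxyl that must close the ring is thus the only one left free.

Step 11
Reactants: 15 benzyl ether
Product: 16 (1R,2R,3R)-4-(4-hydroxy-3,5-dimethoxyphenyl)-1-[4-(tert-butyldimethylsilyloxy)-3,5-dimethoxyphenyl]-2,3-bis(tert-butyldimethylsilyloxymethyl)butan-1-ol
Conditions: H2 (1 atm), Pd/C (10 wt%), EtOAc, rt
Reagents that add atoms: none
Why: Hydrogenolysis of an aryl benzyl ether; under neutral conditions in EtOAc the benzylic C–OH bond is cleaved much more slowly and silyl ethers are inert, so only ring A is unmasked.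

Step 12
Reactants: 16 phenol
Product: 18 (2S,3R,4R,5R)-2-(4-hydroxy-3,5-dimethoxyphenyl)-5-[4-(tert-butyldimethylsilyloxy)-3,5-dimethoxyphenyl]-3,4-bis(tert-butyldimethylsilyloxymethyl)oxolane, via quinone methide 17 (not isolated)
Conditions: graphite anode, Pt cathode, undivided cell, constant current (2 mA cm−2, 2.1 F mol−1), LiClO4 (0.1 M), 2,6-lutidine (3 equiv), MeCN/CH2Cl2, 0 °C; then rt without current
Reagents that add atoms: none
Why: At the carbon anode the free phenol of ring A, assisted by 2,6-lutidine, should lose two electrons and two protons (the phenolic one and one from C2) to give the para-quinone methide 17, either through the phenoxonium ion or by disproportionation of phenoxyl radicals whose ortho and para positions are blocked against coupling. The hydroxyl on C5 then adds to the exocyclic carbon C2 in a 5-exo-trig oxa-conjugate addition that restores the aromatic ring and forms O1–C2. The closest known reaction type is the anodic or chemical oxidation of 4-alkyl-2,6-dimethoxyphenols to quinone methides with capture of an oxygen nucleophile at the benzylic carbon; the intramolecular capture here applies it to a new substrate. C2 is the only new stereocentre and is controlled by C3: in the envelope transition state the silyloxymethyl arm on C3 is pseudo-equatorial and the quinone methide turns away from it, giving the 2,3-trans ring. This is also the more stable C2 epimer, so reversible opening at C2 (possible because ring A is a free phenol) can only reinforce the outcome. C3, C4 and C5 are untouched, and C5 cannot open because ring B is a silyl ether. The step needs oxidation of ring A only: a free phenol with base present is oxidised at a far lower potential than a silyloxy-dimethoxyarene, so ring B and its benzylic carbinol should survive while the charge is held near two electrons per molecule. It also needs a single oxygen nucleophile, which is secured by the silylation of both primary hydroxyls and by the non-nucleophilic solvent and electrolyte; lutidinium is reduced to H2 at the cathode.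

Step 13
Reactants: 18 tris-silyl oxolane
Product: 19 [(2S,3R,4R,5R)-2,5-bis(4-hydroxy-3,5-dimethoxyphenyl)oxolane-3,4-diyl]dimethanol (the target; 2,3-trans, 3,4-trans, 4,5-cis)
Conditions: Bu4NF (4 equiv), AcOH (4 equiv), THF, 0 °C to rt
Reagents that add atoms: none
Why: Fluoride desilylation removes the aryl and both primary alkyl silyl ethers in one operation; the acetic acid buffer and low temperature keep the phenoxides from opening the para-hydroxybenzylic ring bonds, so the cis C4/C5 pair should be preserved.

## Compound list

1 | syringaldehyde (4-hydroxy-3,5-dimethoxybenzaldehyde) | COc1cc(C=O)cc(OC)c1O | starting material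
2 | 4-benzyloxy-3,5-dimethoxybenzaldehyde | COc1cc(C=O)cc(OC)c1OCc1ccccc1 | intermediate
3 | dimethyl succinate | COC(=O)CCC(=O)OC | starting material
4 | methyl 2-(4-benzyloxy-3,5-dimethoxyphenyl)-5-oxooxolane-3-carboxylate (paraconate ester, diastereomer mixture) | COC(=O)C1CC(=O)OC1c1cc(OC)c(OCc2ccccc2)c(OC)c1 | intermediate (not isolated)
5 | (E)-4-(4-benzyloxy-3,5-dimethoxyphenyl)-3-(methoxycarbonyl)but-3-enoic acid | OC(=O)C/C(C(=O)OC)=C\c1cc(OC)c(OCc2ccccc2)c(OC)c1 | intermediate
6 | (R)-4-(4-benzyloxy-3,5-dimethoxyphenyl)-3-(methoxycarbonyl)butanoic acid | OC(=O)C[C@@H](Cc1cc(OC)c(OCc2ccccc2)c(OC)c1)C(=O)OC | intermediate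
7 | (R)-4-(4-benzyloxy-3,5-dimethoxyphenyl)-3-(hydroxymethyl)butanoic acid (present as its carboxylate salt) | OC(=O)C[C@@H](Cc1cc(OC)c(OCc2ccccc2)c(OC)c1)CO | intermediate (not isolated)
8 | (R)-4-(4-benzyloxy-3,5-dimethoxybenzyl)oxolan-2-one | O=C1C[C@@H](Cc2cc(OC)c(OCc3ccccc3)c(OC)c2)CO1 | intermediate
9 | 4-(tert-butyldimethylsilyloxy)-3,5-dimethoxybenzaldehyde | COc1cc(C=O)cc(OC)c1O[Si](C)(C)C(C)(C)C | intermediate
10 | lithium (R)-4-(4-benzyloxy-3,5-dimethoxybenzyl)-4,5-dihydrofuran-2-olate | [Li]OC1=C[C@@H](Cc2cc(OC)c(OCc3ccccc3)c(OC)c2)CO1 | intermediate (not isolated)
11 | (3S,4R)-4-(4-benzyloxy-3,5-dimethoxybenzyl)-3-{[4-(tert-butyldimethylsilyloxy)-3,5-dimethoxyphenyl](hydroxy)methyl}oxolan-2-one, both carbinol epimers | OC(c1cc(OC)c(O[Si](C)(C)C(C)(C)C)c(OC)c1)[C@H]1C(=O)OC[C@@H]1Cc1cc(OC)c(OCc2ccccc2)c(OC)c1 | intermediate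
12 | (3S,4R)-4-(4-benzyloxy-3,5-dimethoxybenzyl)-3-[4-(tert-butyldimethylsilyloxy)-3,5-dimethoxybenzoyl]oxolan-2-one | O=C(c1cc(OC)c(O[Si](C)(C)C(C)(C)C)c(OC)c1)[C@H]1C(=O)OC[C@@H]1Cc1cc(OC)c(OCc2ccccc2)c(OC)c1 | intermediate
13 | (3S,4R)-4-(4-benzyloxy-3,5-dimethoxybenzyl)-3-{(R)-[4-(tert-butyldimethylsilyloxy)-3,5-dimethoxyphenyl](hydroxy)methyl}oxolan-2-one | O[C@@H](c1cc(OC)c(O[Si](C)(C)C(C)(C)C)c(OC)c1)[C@H]1C(=O)OC[C@@H]1Cc1cc(OC)c(OCc2ccccc2)c(OC)c1 | intermediate
14 | (1R,2R,3R)-4-(4-benzyloxy-3,5-dimethoxyphenyl)-1-[4-(tert-butyldimethylsilyloxy)-3,5-dimethoxyphenyl]-2,3-bis(hydroxymethyl)butan-1-ol | O[C@@H](c1cc(OC)c(O[Si](C)(C)C(C)(C)C)c(OC)c1)[C@@H](CO)[C@H](CO)Cc1cc(OC)c(OCc2ccccc2)c(OC)c1 | intermediate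
15 | (1R,2R,3R)-4-(4-benzyloxy-3,5-dimethoxyphenyl)-1-[4-(tert-butyldimethylsilyloxy)-3,5-dimethoxyphenyl]-2,3-bis(tert-butyldimethylsilyloxymethyl)butan-1-ol | O[C@@H](c1cc(OC)c(O[Si](C)(C)C(C)(C)C)c(OC)c1)[C@@H](CO[Si](C)(C)C(C)(C)C)[C@H](CO[Si](C)(C)C(C)(C)C)Cc1cc(OC)c(OCc2ccccc2)c(OC)c1 | intermediate
16 | (1R,2R,3R)-4-(4-hydroxy-3,5-dimethoxyphenyl)-1-[4-(tert-butyldimethylsilyloxy)-3,5-dimethoxyphenyl]-2,3-bis(tert-butyldimethylsilyloxymethyl)butan-1-ol | O[C@@H](c1cc(OC)c(O[Si](C)(C)C(C)(C)C)c(OC)c1)[C@@H](CO[Si](C)(C)C(C)(C)C)[C@H](CO[Si](C)(C)C(C)(C)C)Cc1cc(OC)c(O)c(OC)c1 | intermediate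
17 | 4-{(2R,3R,4R)-4-hydroxy-4-[4-(tert-butyldimethylsilyloxy)-3,5-dimethoxyphenyl]-2,3-bis(tert-butyldimethylsilyloxymethyl)butylidene}-2,6-dimethoxycyclohexa-2,5-dien-1-one (para-quinone methide) | O[C@@H](c1cc(OC)c(O[Si](C)(C)C(C)(C)C)c(OC)c1)[C@@H](CO[Si](C)(C)C(C)(C)C)[C@H](CO[Si](C)(C)C(C)(C)C)C=C1C=C(OC)C(=O)C(OC)=C1 | intermediate (not isolated)
18 | (2S,3R,4R,5R)-2-(4-hydroxy-3,5-dimethoxyphenyl)-5-[4-(tert-butyldimethylsilyloxy)-3,5-dimethoxyphenyl]-3,4-bis(tert-butyldimethylsilyloxymethyl)oxolane | COc1cc([C@H]2O[C@@H](c3cc(OC)c(O[Si](C)(C)C(C)(C)C)c(OC)c3)[C@@H](CO[Si](C)(C)C(C)(C)C)[C@@H]2CO[Si](C)(C)C(C)(C)C)cc(OC)c1O | intermediate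
19 | [(2S,3R,4R,5R)-2,5-bis(4-hydroxy-3,5-dimethoxyphenyl)oxolane-3,4-diyl]dimethanol | COc1cc([C@H]2O[C@@H](c3cc(OC)c(O)c(OC)c3)[C@@H](CO)[C@@H]2CO)cc(OC)c1O | target

## Step count, longest sequence and least certain steps

Total step count: 13. Longest linear sequence: 12 steps (steps 1–4 and 6–13); step 5 is the only side branch.

**Step 12 (key step).** The most likely failure is over-oxidation. The ring A phenol of product 18 is oxidised at nearly the same potential as that of 16, so continued electrolysis would open or oxidise C2 again. Two further risks are capture of the phenoxonium stage at the ipso carbon, giving a spiro-dienone, and sluggish ring closure of the stabilised syringyl quinone methide. The fallback separates oxidation from ring closure with a stoichiometric chemical oxidant. Starting from 16, Ag2O in CH2Cl2 at rt should give the quinone methide 17, which is persistent enough to be freed from silver by filtration. A catalytic amount of Et3N, or of a weak acid, in CH2Cl2 should then close 17 to 18, where the route is rejoined. The product never meets the oxidant, and no compound outside the list is made.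

**Step 8.** Hydride may be delivered to the other carbonyl face through a cation-bridged arrangement of the two carbonyl groups, or the basic borohydride may enolise the β-keto lactone so that 12 is returned. The fallback replaces substrate control by catalyst control. Starting from 12, asymmetric transfer hydrogenation with RuCl(p-cymene)[(R,R)-TsDPEN] in HCO2H/Et3N should set the aryl carbinol by the ligand, while the labile α-carbon equilibrates to the trans arrangement, and give 13 directly. The (R,R) sense is assigned by analogy with simple aryl alkyl ketones, and the antipode is available should it prove opposite. No new compound is made.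

**Step 3.** Enantiofacial discrimination may be incomplete or turnover slow, because the alkene is trisubstituted and carries a 3,4,5-trioxygenated aryl group; any Z-isomer in 5 would erode selectivity further. The fallback is resolution. Starting from 5, hydrogenation with the achiral catalyst [Rh(cod)(dppb)]BF4 should give racemic 4-(4-benzyloxy-3,5-dimethoxyphenyl)-3-(methoxycarbonyl)butanoic acid F1. Crystallisation with 1-phenylethylamine (whichever enantiomer gives the less soluble salt with the R acid) should give the 1-phenylethylammonium salt of the (R)-acid F2, and acidification returns 6.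

**Step 10.** Silylation may spread to the secondary benzylic hydroxyl or stall at the mono-silyl stage, with silyl migration between the 1,3-related oxygens. The fallback masks the C5 oxygen before the lactone is opened. Starting from 13, 2-methoxypropene with catalytic pyridinium p-toluenesulfonate should give the 2-methoxypropan-2-yl ether of 13 F3. LiBH4 should reduce it to the corresponding 2,3-bis(hydroxymethyl) diol F4, and excess TBSCl/imidazole should give the bis-TBS ether F5. Brief treatment with pyridinium p-toluenesulfonate in MeOH at 0 °C removes the mixed acetal only and returns 15.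

**Step 6.** The lithium aldolate may revert (retro-aldol) or conversion may stay incomplete with the electron-rich aldehyde, and the epimer mixture makes purification awkward. The fallback forms the C4–C5 bond by acylation. Starting from 9, Pinnick oxidation should give 4-(tert-butyldimethylsilyloxy)-3,5-dimethoxybenzoic acid F6, and oxalyl chloride with catalytic DMF should give 4-(tert-butyldimethylsilyloxy)-3,5-dimethoxybenzoyl chloride F7. Acylation of enolate 10 (from 8 with two equivalents of LiN(iPr)2) with F7 should give keto lactone 12 directly, where the route is rejoined without passing through 11.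

## Further compounds

F0 | step 12 | none | none
F0 | step 8 | none | none
F1 | step 3 | racemic 4-(4-benzyloxy-3,5-dimethoxyphenyl)-3-(methoxycarbonyl)butanoic acid | OC(=O)CC(Cc1cc(OC)c(OCc2ccccc2)c(OC)c1)C(=O)OC
F2 | step 3 | 1-phenylethylammonium (R)-4-(4-benzyloxy-3,5-dimethoxyphenyl)-3-(methoxycarbonyl)butanoate (one enantiomer of the amine, its stereochemistry not shown) | [O-]C(=O)C[C@@H](Cc1cc(OC)c(OCc2ccccc2)c(OC)c1)C(=O)OC.CC([NH3+])c1ccccc1
F3 | step 10 | (3S,4R)-4-(4-benzyloxy-3,5-dimethoxybenzyl)-3-{(R)-[4-(tert-butyldimethylsilyloxy)-3,5-dimethoxyphenyl](2-methoxypropan-2-yloxy)methyl}oxolan-2-one | COC(C)(C)O[C@@H](c1cc(OC)c(O[Si](C)(C)C(C)(C)C)c(OC)c1)[C@H]1C(=O)OC[C@@H]1Cc1cc(OC)c(OCc2ccccc2)c(OC)c1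
F4 | step 10 | (2R,3R)-2-(4-benzyloxy-3,5-dimethoxybenzyl)-3-{(R)-[4-(tert-butyldimethylsilyloxy)-3,5-dimethoxyphenyl](2-methoxypropan-2-yloxy)methyl}butane-1,4-diol | COC(C)(C)O[C@@H](c1cc(OC)c(O[Si](C)(C)C(C)(C)C)c(OC)c1)[C@@H](CO)[C@H](CO)Cc1cc(OC)c(OCc2ccccc2)c(OC)c1
F5 | step 10 | bis(tert-butyldimethylsilyl) ether of F4 at both primary hydroxyls | COC(C)(C)O[C@@H](c1cc(OC)c(O[Si](C)(C)C(C)(C)C)c(OC)c1)[C@@H](CO[Si](C)(C)C(C)(C)C)[C@H](CO[Si](C)(C)C(C)(C)C)Cc1cc(OC)c(OCc2ccccc2)c(OC)c1
F6 | step 6 | 4-(tert-butyldimethylsilyloxy)-3,5-dimethoxybenzoic acid | COc1cc(C(=O)O)cc(OC)c1O[Si](C)(C)C(C)(C)C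
F7 | step 6 | 4-(tert-butyldimethylsilyloxy)-3,5-dimethoxybenzoyl chloride | COc1cc(C(Cl)=O)cc(OC)c1O[Si](C)(C)C(C)(C)C
A1 | alternative 1 | dimethyl (2S,3S)-2,5-bis(4-benzyloxy-3,5-dimethoxyphenyl)-2,3-dihydrofuran-3,4-dicarboxylate (2,3-trans) | COc1cc([C@H]2OC(c3cc(OC)c(OCc4ccccc4)c(OC)c3)=C(C(=O)OC)[C@@H]2C(=O)OC)cc(OC)c1OCc1ccccc1
A2 | alternative 1 | dimethyl 2-(4-benzyloxy-3,5-dimethoxybenzoyl)but-2-enedioate | COC(=O)C=C(C(=O)OC)C(=O)c1cc(OC)c(OCc2ccccc2)c(OC)c1
A3 | alternative 1 | 1-(4-benzyloxy-3,5-dimethoxybenzyl)thiolan-1-ium bromide | COc1cc(C[S+]2CCCC2)cc(OC)c1OCc1ccccc1.[Br-]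
A4 | alternative 2 | (4R,5R)-5-(3,5-dimethoxy-4-methanesulfonyloxyphenyl)-4-(tert-butyldiphenylsilyloxymethyl)oxolan-2-one (4,5-cis) | O=C1O[C@@H](c2cc(OC)c(OS(C)(=O)=O)c(OC)c2)[C@@H](CO[Si](c2ccccc2)(c2ccccc2)C(C)(C)C)C1
A5 | alternative 2 | (E)-4-(tert-butyldiphenylsilyloxy)but-2-enal | O=C/C=C/CO[Si](c1ccccc1)(c1ccccc1)C(C)(C)C
A6 | alternative 2 | 4-formyl-2,6-dimethoxyphenyl methanesulfonate | COc1cc(C=O)cc(OC)c1OS(C)(=O)=O
A7 | alternative 3 | (2S,3R,4S,5R)-2,5-bis(4-benzyloxy-3,5-dimethoxyphenyl)-3-(tert-butyldimethylsilyloxymethyl)-4-vinyloxolane | COc1cc([C@H]2O[C@@H](c3cc(OC)c(OCc4ccccc4)c(OC)c3)[C@@H](C=C)[C@@H]2CO[Si](C)(C)C(C)(C)C)cc(OC)c1OCc1ccccc1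
A8 | alternative 3 | (2S,3R)-2-(4-benzyloxy-3,5-dimethoxyphenyl)-3-(tert-butyldimethylsilyloxymethyl)-3,6-dihydro-2H-pyran | COc1cc([C@H]2OCC=C[C@@H]2CO[Si](C)(C)C(C)(C)C)cc(OC)c1OCc1ccccc1
A9 | alternative 3 | (4-benzyloxy-3,5-dimethoxyphenyl)diazomethane | COc1cc(C=[N+]=[N-])cc(OC)c1OCc1ccccc1
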